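Readings and results are simulated on assumed constants, and the scatter is random.

No reading of this flask exists, so neither order can be measured; we reckon them from the intermediate, the gap between substrate lost and product found.

| setting | maple | alder | cedar | flask |
|---|---|---|---|---|
| substrate | 47 mM | 47 mM | 47 mM | 47 mM |
| reagent | 0.70 equiv | 0.70 equiv | 1 equiv | 0.700 equiv |
| free catalyst | 3.4 mol% | 7.5 mol% | 5 mol% | 5 mol% |
| remark | run made earlier | run made earlier | run made earlier |  |

| run | time / min | product / % | substrate / % |
|---|---|---|---|
| maple | 0.333 | 1.5 | 95.1 |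
| maple | 1.00 | 7.9 | 84.4 |
| maple | 1.50 | 13.5 | 79.4 |
| maple | 2.50 | 22.2 | 68.0 |
| maple | 4.00 | 32.3 | 54.0 |
| maple | 5.00 | 37.4 | 47.4 |
| maple | 6.00 | 41.9 | 41.9 |
| alder | 0.833 | 17.3 | 73.9 |
| alder | 1.50 | 31.5 | 58.8 |
| alder | 2.50 | 43.8 | 43.3 |
| alder | 3.00 | 48.7 | 37.5 |
| alder | 4.00 | 52.9 | 29.3 |
| alder | 5.00 | 56.2 | 24.5 |
| alder | 6.00 | 57.4 | 21.3 |
| cedar | 0.500 | 6.8 | 88.5 |
| cedar | 1.50 | 23.3 | 69.9 |
| cedar | 3.00 | 42.2 | 50.3 |
| cedar | 4.00 | 49.9 | 40.6 |
| cedar | 6.00 | 61.3 | 28.0 |

(scatter of a reading: 0.5 percentage points)

- apparent order in free catalyst when 10% of the substrate are converted (percent change of the rate of making product for one percent more free catalyst charged)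
- apparent order in reagent when 10% of the substrate are converted (percent change of the rate of making product for one percent more reagent charged)

- the analysis behind the earlier runs scatters by 0.5 percentage points, standard deviation

1. Take a pool filled steadily and emptied with rate constant k, which we take as proportional to reagent and to free catalyst. After time t, product flows at a share 1 − exp(−n) of the filling rate, so the reagent order is s = n/(exp n − 1). Here n = kt at the chosen conversion.

2. Free catalyst cancels in n: it raises k and shortens t by the same factor. So in this reckoning s does not depend on the catalyst loading, and the catalyst order is 1.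

3. Scatter in the maple run puts 3.49% on t, 6.76% on the pool and 12.6% on the product slope. The slope is the weakest reading, yet at a trial n = 1 an error of that size moves s by 0.0415.

4. Maple's slope 0.112 min⁻¹ over its pool 7.40% gives k = 1.51 min⁻¹, and its substrate loss gives t = 0.621 min. Their product is the pool count n, the lifetimes of the pool elapsed by 10% conversion: 0.940. The flask has maple's reagent charge, so we reckon s = 0.602 for the flask.

The forecast gave 1.03 (0.85 to 1.25) and 0.4 (0.15 to 0.7), the second “well below 1 because of the buffering intermediate pool”.

The flask gives 1.0 and 0.57.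

    reagent ⇌ dormant form (K = 28.0, k = 0.00190 s⁻¹)
    substrate + free catalyst ⇌ free catalyst + intermediate (K = 1.60, k = 1.80 M⁻¹ s⁻¹)
    reagent + free catalyst + intermediate → free catalyst + product (k = 570 M⁻² s⁻¹)
    free catalyst → spent catalyst (k = 3.10 × 10⁻⁴ s⁻¹)

With n = 0.940, a steadily filled pool at 10% conversion is made 1.64 times as fast as it is used up, so it is still filling. In the flask, intermediate is still filling at 2.15 min: each step taken net, it is made faster than it is used up, by a factor of 1.16.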